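## Retrosynthetic overview

1. The route rests on the saturated ring of the tetralin. C1 (bearing ring C), C2 (CH2OH), C3 (carbinol carbon with CH2OH) and C4 (H2), fused through C4a/C8a to alkoxyarene ring A, are read as the [4+2] adduct of an aryl-substituted o-quinodimethane (termini C1 and C4) with a C2–C3 two-carbon unit supplied by an allenoate.
2. The tetrahydrofuran is the last ring. It is cut at O1′–C2′ (acid closure of a benzylic alcohol) and at C2′–C3′ (Evans syn aldol of the ring B aldehyde with a malic-acid-derived imide that already holds C4′ and ring D).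
3. In the tetralin, the C3 carbinol and its CH2OH come from the exocyclic methylene by dihydroxylation. The C2 CH2OH comes from the ester by reduction and epimerisation through the aldehyde.
4. The o-quinodimethane comes from a 1-arylbenzocyclobutene, made by Parham cyclisation of a 2,2-diarylethyl bromide. Its biaryl comes from a Suzuki coupling of two vanillin-type arenes.
5. Order of ring formation: cyclobutene (step 13), tetralin ring (step 17), tetrahydrofuran (step 31).

Key step: step 17

Remark on locants: tetralin atoms are C1 (aryl), C2, C3, C4, C4a, C8a. Tetrahydrofuran atoms are O1′, C2′ (aryl), C3′ (CH2OH), C4′ (OH, benzyl), C5′ (H2). Ring A is the tetralin arene, ring B the arene on C2′, ring C the arene on C1, and ring D the arene of the benzyl group.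

Remark on the chemistry: the SMILES shows the benzyl group on C4′ as 3-hydroxy-4-methoxybenzyl, so ring D is drawn from 3-(benzyloxy)-4-methoxybenzyl alcohol.

## Route

Step 1
Reactants: 1 5-bromovanillin
Product: 2 4-(benzyloxy)-3-bromo-5-methoxybenzaldehyde
Conditions: BnBr, K2CO3, DMF, 60 °C
Reagents that add atoms: benzyl bromide, BrCc1ccccc1
Why: Williamson etherification of the acidic phenol is reliable, and benzyl is chosen because all four phenol groups can be freed together by hydrogenolysis in the last step.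

Step 2
Reactants: 2 4-(benzyloxy)-3-bromo-5-methoxybenzaldehyde
Product: 3 2-[4-(benzyloxy)-3-bromo-5-methoxyphenyl]-1,3-dioxolane
Conditions: ethylene glycol, p-TsOH (cat.), toluene, reflux, Dean–Stark trap
Reagents that add atoms: ethylene glycol, OCCO
Why: Acid-catalysed acetalisation with azeotropic removal of water masks the aldehyde against the organolithium, ylide, borane and hydride reagents that follow.

Step 3
Reactants: 3 2-[4-(benzyloxy)-3-bromo-5-methoxyphenyl]-1,3-dioxolane
Product: 4 ring B pinacol boronate (Bpin in place of Br in 3)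
Conditions: B2pin2, Pd(dppf)Cl2 (3 mol %), KOAc, 1,4-dioxane, 90 °C
Reagents that add atoms: bis(pinacolato)diboron, CC1(C)OB(OC1(C)C)B1OC(C)(C)C(C)(C)O1
Why: Miyaura borylation converts the aryl bromide into the boronate under weakly basic conditions that leave the acetal and benzyl ether untouched.

Step 4
Reactants: 5 4-bromo-2-methoxyphenol
Product: 6 4-bromo-2-iodo-6-methoxyphenol
Conditions: NIS, p-TsOH (cat.), MeCN, rt
Reagents that add atoms: N-iodosuccinimide, O=C1CCC(=O)N1I
Why: Electrophilic aromatic iodination is directed by the free hydroxyl group, whose para position is blocked by bromine, so iodine enters the open ortho position.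

Step 5
Reactants: 6 4-bromo-2-iodo-6-methoxyphenol
Product: 7 2-(benzyloxy)-5-bromo-1-iodo-3-methoxybenzene
Conditions: BnBr, K2CO3, DMF, rt
Reagents that add atoms: benzyl bromide, BrCc1ccccc1
Why: Williamson etherification protects the ring C phenol in the same way as the others.

Step 6
Reactants: 4 ring B pinacol boronate; 7 2-(benzyloxy)-5-bromo-1-iodo-3-methoxybenzene
Product: 8 biaryl bromide, 2-[2,2′-bis(benzyloxy)-5′-bromo-3,3′-dimethoxybiphenyl-5-yl]-1,3-dioxolane
Conditions: Pd(PPh3)4 (5 mol %), Na2CO3 (2 M aq.), DME, 70 °C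
Reagents that add atoms: none
Why: In this Suzuki–Miyaura coupling zerovalent palladium inserts into the C–I bond much faster than into the C–Br bond, so the bromide survives as the handle for step 8, and the axis carries only two ortho substituents and is not a stereo element.

Step 7
Reactants: 9 6-bromoisovanillin
Product: 10 5-(benzyloxy)-2-bromo-4-methoxybenzaldehyde
Conditions: BnBr, K2CO3, DMF, rt
Reagents that add atoms: benzyl bromide, BrCc1ccccc1
Why: Williamson etherification protects the ring A phenol.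

Step 8
Reactants: 8 biaryl bromide; 10 5-(benzyloxy)-2-bromo-4-methoxybenzaldehyde
Product: 12 racemic diaryl carbinol (ring C–CH(OH)–ring A, ring A still brominated ortho to the carbinol), via aryllithium 11 (not isolated)
Conditions: n-BuLi, THF, −78 °C; then 10, −78 °C; H2O
Reagents that add atoms: none
Why: Bromine–lithium exchange is followed by 1,2-addition to the aldehyde, which at −78 °C is faster than exchange with the aryl bromide of 10, and the racemic carbinol centre is erased in step 9.

Step 9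
Reactants: 12 racemic diaryl carbinol
Product: 13 diaryl ketone
Conditions: MnO2, CH2Cl2, rt
Reagents that add atoms: none
Why: MnO2 oxidation of a doubly benzylic alcohol is selective and neutral, so the acetal and ethers are safe.

Step 10
Reactants: 13 diaryl ketone
Product: 14 1,1-diarylethene
Conditions: Ph3PCH3Br, KOt-Bu, THF, 0 → 50 °C
Reagents that add atoms: methyltriphenylphosphonium bromide, C[P+](c1ccccc1)(c1ccccc1)c1ccccc1.[Br-]
Why: Wittig methylenation works on a non-enolisable diaryl ketone and does not touch the aryl bromide.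

Step 11
Reactants: 14 1,1-diarylethene
Product: 16 racemic 2,2-diarylethanol, via B-alkyl-9-BBN adduct 15 (not isolated)
Conditions: 9-BBN, THF, 65 °C; then NaOH (aq.), H2O2, 0 °C → rt
Reagents that add atoms: hydrogen peroxide, OO
Why: Hydroboration–oxidation places boron on the open CH2 terminus (anti-Markovnikov), and the racemic methine centre is of no consequence because it becomes planar in step 17.

Step 12
Reactants: 16 racemic 2,2-diarylethanol
Product: 17 racemic 2,2-diarylethyl bromide
Conditions: CBr4, PPh3, 2,6-lutidine, CH2Cl2, −20 → 0 °C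
Reagents that add atoms: carbon tetrabromide, BrC(Br)(Br)Br
Why: In the Appel bromination bromide displaces the alkoxyphosphonium group by SN2, and running it cold in a non-ionising solvent lets the displacement outrun participation of the electron-rich aryl groups.

Step 13
Reactants: 17 racemic 2,2-diarylethyl bromide
Product: 19 racemic 1-arylbenzocyclobutene (4-benzyloxy-5-methoxy pattern as in ring A, acetal-masked biaryl on the ring carbon), via aryllithium 18 (not isolated)
Conditions: n-BuLi, THF, −100 °C → rt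
Reagents that add atoms: none
Why: In this Parham cyclisation exchange at the aryl bromide is faster than attack on the primary bromide at −100 °C, and on warming the aryllithium closes the four-membered ring by 4-exo-tet displacement, helped by the geminal aryl group.

Step 14
Reactants: 20 (−)-8-phenylmenthol
Product: 21 (−)-8-phenylmenthyl bromoacetate
Conditions: BrCH2COBr, pyridine, CH2Cl2, 0 °C
Reagents that add atoms: bromoacetyl bromide, BrCC(Br)=O
Why: O-Acylation with a very reactive acyl bromide overcomes the hindrance of the secondary alcohol without touching its stereocentres.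

Step 15
Reactants: 21 (−)-8-phenylmenthyl bromoacetate
Product: 23 (−)-8-phenylmenthyl (triphenylphosphoranylidene)acetate, via phosphonium bromide 22 (not isolated)
Conditions: PPh3, toluene, 60 °C; then NaOH (aq.), CH2Cl2, 0 °C
Reagents that add atoms: triphenylphosphine, c1ccc(cc1)P(c1ccccc1)c1ccccc1
Why: SN2 quaternisation of the phosphine by the α-bromo ester and deprotonation of the acidic salt give the stabilised ylide.

Step 16
Reactants: 23 (−)-8-phenylmenthyl (triphenylphosphoranylidene)acetate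
Product: 24 (−)-8-phenylmenthyl buta-2,3-dienoate
Conditions: AcCl, Et3N, CH2Cl2, 0 °C → rt
Reagents that add atoms: acetyl chloride, CC(Cl)=O
Why: Wittig olefination of ketene, generated in the flask by dehydrochlorination of acetyl chloride, is the standard access to buta-2,3-dienoates.

Step 17
Reactants: 19 racemic 1-arylbenzocyclobutene; 24 (−)-8-phenylmenthyl buta-2,3-dienoate
Product: 26 (−)-8-phenylmenthyl (1S,2S)-1-aryl-7-(benzyloxy)-6-methoxy-3-methylidene-1,2,3,4-tetrahydronaphthalene-2-carboxylate (1,2-cis), via (E)-o-quinodimethane 25 (not isolated)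
Conditions: 24 (4 equiv), BHT (cat.), 1,2-dichlorobenzene, 150 °C, sealed tube, argon; separation of diastereomers
Reagents that add atoms: none
Why: Heating opens the four-membered ring of 19 by a conrotatory four-electron electrocyclic process in which the aryl group turns outward, and the transient (E)-o-quinodimethane 25 is trapped in a concerted suprafacial [4+2] cycloaddition by the ester-bearing C=C of 24, which restores the aromaticity of ring A. The closest known reaction type is the thermolysis of 1-arylbenzocyclobutenes in the presence of acrylate or fumarate dienophiles, the classical aryltetralin construction, and buta-2,3-dienoates are established Diels–Alder partners at their conjugated double bond. The one new ring (C1–C2–C3–C4–C4a–C8a) closes by intermolecular cycloaddition, the C1–C2 and C3–C4 bonds forming in the same step and the distal allene carbon remaining as the exocyclic methylene on C3. The relative configuration of C1 and C2 follows from the E geometry of the diene and the endo position of the ester (1,2-cis), and the absolute sense from the 8-phenylmenthyl group, whose phenyl ring stacks over the Re face of the ester-bearing carbon in the s-trans enoate so that the diene meets the Si face. Regioselectivity comes from the match of the larger HOMO coefficient at the unsubstituted CH2 terminus with the larger LUMO coefficient at the central allene carbon (ortho rule), and site selectivity from the lower LUMO of the conjugated double bond. Since a purely thermal auxiliary bias may be modest, the auxiliary also turns every unwanted adduct into a diastereomer that is removed by chromatography or crystallisation before step 18.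

Step 18
Reactants: 26 1,2-cis methylidene tetralin ester
Product: 27 (1S,2S,3S)-diol ester (C3–OH anti to ring C and to the ester, C3–CH2OH syn to them)
Conditions: OsO4 (2 mol %), NMO, acetone/H2O, rt
Reagents that add atoms: N-methylmorpholine N-oxide, C[N+]1([O-])CCOCC1; water, O
Why: In this Upjohn dihydroxylation C3 is set by the substrate, because the pseudoaxial C1 aryl group (1,3 to C3) and the cis C2 ester cover one face, so OsO4 adds from the other, and the hindered ester resists lactonisation.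

Step 19
Reactants: 27 diol ester
Product: 28 spiro-acetonide ester (2,2-dimethyl-1,3-dioxolane on C3–O and C3–CH2O)
Conditions: 2-methoxypropene, PPTS (cat.), CH2Cl2, 0 °C
Reagents that add atoms: 2-methoxypropene, COC(C)=C
Why: Kinetic acetonide formation from the 1,2-diol under very mild acid blocks lactonisation and retro-aldol cleavage and leaves the aryl dioxolane intact.

Step 20
Reactants: 28 spiro-acetonide ester
Product: 29 1,2-cis primary alcohol (C2–CH2OH syn to ring C)
Conditions: LiAlH4, THF, 0 → 40 °C; H2O, NaOH (aq.) work-up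
Reagents that add atoms: none
Why: Hydride reduction of the ester cleaves the auxiliary, which is recovered, and touches no stereocentre.

Step 21
Reactants: 29 1,2-cis primary alcohol
Product: 30 1,2-cis aldehyde
Conditions: Dess–Martin periodinane, pyridine, CH2Cl2, 0 °C → rt
Reagents that add atoms: none
Why: Buffered Dess–Martin oxidation of the only free hydroxyl group gives the aldehyde without acid damage to the two acetals.

Step 22
Reactants: 30 1,2-cis aldehyde
Product: 32 1,2-trans primary alcohol (C2 as in the target), via trans aldehyde 31 (not isolated)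
Conditions: DBU (0.3 equiv), CH2Cl2, rt; then MeOH, NaBH4, 0 °C
Reagents that add atoms: none
Why: Base-mediated epimerisation through the enolate sets C2 under thermodynamic control, since the trans isomer has ring C, the formyl group and the C3–CH2O branch all equatorial, α-epimerisation of β-alkoxy aldehydes is far faster than loss of alkoxide, and borohydride reduction then fixes the result.

Step 23
Reactants: 32 1,2-trans primary alcohol
Product: 33 triol aldehyde (free C2–CH2OH, C3–OH, C3–CH2OH; CHO on ring B)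
Conditions: 1 M HCl, THF, 40 °C
Reagents that add atoms: water, O
Why: Aqueous acid hydrolysis removes the acetonide and the aryl dioxolane together, so no selectivity between the two acetals is needed.

Step 24
Reactants: 33 triol aldehyde
Product: 34 diacetate aldehyde (both primary hydroxyl groups acetylated, tertiary C3–OH free)
Conditions: Ac2O, pyridine, rt
Reagents that add atoms: acetic anhydride, CC(=O)OC(C)=O
Why: Acetylation caps the two primary alcohols only, and the acetates fall off without an extra step in the reduction of step 30.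

Step 25
Reactants: 35 (S)-malic acid
Product: 36 [(2S,4S)-2-tert-butyl-5-oxo-1,3-dioxolan-4-yl]acetic acid (cis)
Conditions: t-BuCHO, p-TsOH (cat.), H2SO4 (cat.), pentane, reflux, Dean–Stark trap; recrystallisation
Reagents that add atoms: pivalaldehyde, CC(C)(C)C=O
Why: Acid-catalysed acetalisation of the α-hydroxy acid unit gives the five-membered dioxolanone, whose new acetal centre is set by the thermodynamic preference for the cis isomer and purified by recrystallisation.

Step 26
Reactants: 37 3-(benzyloxy)-4-methoxybenzyl alcohol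
Product: 38 3-(benzyloxy)-4-methoxybenzyl bromide
Conditions: PBr3, Et2O, 0 °C
Reagents that add atoms: phosphorus tribromide, BrP(Br)Br
Why: Bromination of an activated benzylic alcohol with PBr3 is fast at low temperature.

Step 27
Reactants: 36 cis-dioxolanone acetic acid; 38 3-(benzyloxy)-4-methoxybenzyl bromide
Product: 40 [(2S,4S)-4-[3-(benzyloxy)-4-methoxybenzyl]-2-tert-butyl-5-oxo-1,3-dioxolan-4-yl]acetic acid, via dilithio dianion 39 (not isolated)
Conditions: LiN(SiMe3)2 (2.2 equiv), THF, −78 °C; then 38, −78 → −20 °C; 1 M HCl to pH 3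
Reagents that add atoms: none
Why: In this enolate alkylation with self-regeneration of the stereocentre the tert-butyl group of the acetal shields one face, so the benzyl bromide enters anti to it in the place of the former hydrogen, which fixes C4′ in the S configuration of the target.

Step 28
Reactants: 40 alkylated dioxolanone acetic acid; 41 (S)-4-benzyloxazolidin-2-one
Product: 43 N-acyl oxazolidinone (imide of 40), via mixed pivalic anhydride 42 (not isolated)
Conditions: PivCl, Et3N, THF, −20 °C; then LiCl, 41, rt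
Reagents that add atoms: none
Why: N-Acylation through the mixed pivalic anhydride takes place at the less hindered carbonyl group and touches no stereocentre.

Step 29
Reactants: 43 N-acyl oxazolidinone; 34 diacetate aldehyde
Product: 45 syn aldol (C2′ S, C3′ R), via (Z)-boron enolate 44 (not isolated)
Conditions: 43 (2 equiv), Bu2BOTf, i-Pr2NEt, CH2Cl2, −78 → 0 °C; then 34, −78 → 0 °C; pH 7 buffer, MeOH, H2O2, 0 °C
Reagents that add atoms: none
Why: In the Evans syn aldol the (Z)-boron enolate reacts through a Zimmerman–Traxler chair, the benzyl group of the (S)-auxiliary fixes the enolate face and so sets C2′ and C3′ together, the covalent boron enolate has little tendency to expel the β-oxygen, and excess enolate tolerates the free tertiary hydroxyl group.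

Step 30
Reactants: 45 syn aldol
Product: 46 heptaol (tetra-O-benzyl)
Conditions: LiBH4 (excess), THF/MeOH, 0 °C → rt
Reagents that add atoms: none
Why: Borohydride reduction takes imide, dioxolanone and acetate carbonyl groups in one operation (reductive removal of the auxiliary), no stereocentre is touched, and any lactone formed by acyl transfer to the C2′ hydroxyl group is reduced to the same heptaol.

Step 31
Reactants: 46 heptaol
Product: 47 tetra-O-benzyl ether of the target (tetrahydrofuran closed)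
Conditions: CSA (10 mol %), CH2Cl2/THF, 0 °C → rt
Reagents that add atoms: none
Why: In this acid-catalysed SN1 cycloetherification only the C2′ alcohol (para to a benzyloxy group) ionises, only the C5′ hydroxyl group reaches the cation through a five-membered ring, and reversible closure places ring B trans to the C3′ CH2OH group, the configuration the aldol had already delivered.

Step 32
Reactants: 47 tetra-O-benzyl ether
Product: 48 target CNP0252244.1
Conditions: H2 (1 atm), Pd/C (10 %), EtOAc/EtOH, rt, stopped after four equivalents of H2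
Reagents that add atoms: none
Why: Catalytic hydrogenolysis cleaves the four aryl benzyl ethers faster than the cyclic benzylic C2′–O1′ bond and avoids the acid that would isomerise the tetrahydrofuran half.

## Compound list

1 | 5-bromovanillin | COc1cc(C=O)cc(Br)c1O | starting material
2 | 4-(benzyloxy)-3-bromo-5-methoxybenzaldehyde | COc1cc(C=O)cc(Br)c1OCc1ccccc1 | intermediate
3 | 2-[4-(benzyloxy)-3-bromo-5-methoxyphenyl]-1,3-dioxolane | COc1cc(C2OCCO2)cc(Br)c1OCc1ccccc1 | intermediate
4 | ring B pinacol boronate | COc1cc(C2OCCO2)cc(B2OC(C)(C)C(C)(C)O2)c1OCc1ccccc1 | intermediate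
5 | 4-bromo-2-methoxyphenol | COc1cc(Br)ccc1O | starting material
6 | 4-bromo-2-iodo-6-methoxyphenol | COc1cc(Br)cc(I)c1O | intermediate
7 | 2-(benzyloxy)-5-bromo-1-iodo-3-methoxybenzene | COc1cc(Br)cc(I)c1OCc1ccccc1 | intermediate
8 | biaryl bromide | COc1cc(C2OCCO2)cc(-c2cc(Br)cc(OC)c2OCc2ccccc2)c1OCc1ccccc1 | intermediate
9 | 6-bromoisovanillin | COc1cc(Br)c(C=O)cc1O | starting material
10 | 5-(benzyloxy)-2-bromo-4-methoxybenzaldehyde | COc1cc(Br)c(C=O)cc1OCc1ccccc1 | intermediate
11 | aryllithium from 8 | COc1cc(C2OCCO2)cc(-c2cc([Li])cc(OC)c2OCc2ccccc2)c1OCc1ccccc1 | intermediate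
12 | diaryl carbinol (racemic) | COc1cc(C2OCCO2)cc(-c2cc(C(O)c3cc(OCc4ccccc4)c(OC)cc3Br)cc(OC)c2OCc2ccccc2)c1OCc1ccccc1 | intermediate
13 | diaryl ketone | COc1cc(C2OCCO2)cc(-c2cc(C(=O)c3cc(OCc4ccccc4)c(OC)cc3Br)cc(OC)c2OCc2ccccc2)c1OCc1ccccc1 | intermediate
14 | 1,1-diarylethene | COc1cc(C2OCCO2)cc(-c2cc(C(=C)c3cc(OCc4ccccc4)c(OC)cc3Br)cc(OC)c2OCc2ccccc2)c1OCc1ccccc1 | intermediate
15 | B-(2,2-diarylethyl)-9-BBN (racemic) | COc1cc(C2OCCO2)cc(-c2cc(C(CB3C4CCCC3CCC4)c3cc(OCc4ccccc4)c(OC)cc3Br)cc(OC)c2OCc2ccccc2)c1OCc1ccccc1 | intermediate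
16 | 2,2-diarylethanol (racemic) | COc1cc(C2OCCO2)cc(-c2cc(C(CO)c3cc(OCc4ccccc4)c(OC)cc3Br)cc(OC)c2OCc2ccccc2)c1OCc1ccccc1 | intermediate
17 | 2,2-diarylethyl bromide (racemic) | COc1cc(C2OCCO2)cc(-c2cc(C(CBr)c3cc(OCc4ccccc4)c(OC)cc3Br)cc(OC)c2OCc2ccccc2)c1OCc1ccccc1 | intermediate
18 | aryllithium from 17 (racemic) | COc1cc(C2OCCO2)cc(-c2cc(C(CBr)c3cc(OCc4ccccc4)c(OC)cc3[Li])cc(OC)c2OCc2ccccc2)c1OCc1ccccc1 | intermediate
19 | 1-arylbenzocyclobutene (racemic) | COc1cc(C2OCCO2)cc(-c2cc(C3Cc4cc(OC)c(OCc5ccccc5)cc34)cc(OC)c2OCc2ccccc2)c1OCc1ccccc1 | intermediate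
20 | (−)-8-phenylmenthol | CC(C)(c1ccccc1)[C@@H]1CC[C@@H](C)C[C@H]1O | starting material
21 | (−)-8-phenylmenthyl bromoacetate | BrCC(=O)O[C@@H]1C[C@H](C)CC[C@H]1C(C)(C)c1ccccc1 | intermediate
22 | phosphonium bromide of 21 | [Br-].O=C(C[P+](c1ccccc1)(c1ccccc1)c1ccccc1)O[C@@H]1C[C@H](C)CC[C@H]1C(C)(C)c1ccccc1 | intermediate
23 | (−)-8-phenylmenthyl (triphenylphosphoranylidene)acetate | O=C(C=P(c1ccccc1)(c1ccccc1)c1ccccc1)O[C@@H]1C[C@H](C)CC[C@H]1C(C)(C)c1ccccc1 | intermediate
24 | (−)-8-phenylmenthyl buta-2,3-dienoate | C=C=CC(=O)O[C@@H]1C[C@H](C)CC[C@H]1C(C)(C)c1ccccc1 | intermediate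
25 | (E)-o-quinodimethane | COc1cc(C2OCCO2)cc(-c2cc(/C=C3\C=C(OCc4ccccc4)C(OC)=CC3=C)cc(OC)c2OCc2ccccc2)c1OCc1ccccc1 | intermediate
26 | 1,2-cis methylidene tetralin ester | COc1cc(C2OCCO2)cc(-c2cc([C@H]3c4cc(OCc5ccccc5)c(OC)cc4CC(=C)[C@H]3C(=O)O[C@@H]3C[C@H](C)CC[C@H]3C(C)(C)c3ccccc3)cc(OC)c2OCc2ccccc2)c1OCc1ccccc1 | intermediate
27 | diol ester | COc1cc(C2OCCO2)cc(-c2cc([C@H]3c4cc(OCc5ccccc5)c(OC)cc4C[C@@](O)(CO)[C@H]3C(=O)O[C@@H]3C[C@H](C)CC[C@H]3C(C)(C)c3ccccc3)cc(OC)c2OCc2ccccc2)c1OCc1ccccc1 | intermediate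
28 | spiro-acetonide ester | COc1cc(C2OCCO2)cc(-c2cc([C@H]3c4cc(OCc5ccccc5)c(OC)cc4C[C@@]4(COC(C)(C)O4)[C@H]3C(=O)O[C@@H]3C[C@H](C)CC[C@H]3C(C)(C)c3ccccc3)cc(OC)c2OCc2ccccc2)c1OCc1ccccc1 | intermediate
29 | 1,2-cis primary alcohol | COc1cc(C2OCCO2)cc(-c2cc([C@H]3c4cc(OCc5ccccc5)c(OC)cc4C[C@@]4(COC(C)(C)O4)[C@H]3CO)cc(OC)c2OCc2ccccc2)c1OCc1ccccc1 | intermediate
30 | 1,2-cis aldehyde | COc1cc(C2OCCO2)cc(-c2cc([C@H]3c4cc(OCc5ccccc5)c(OC)cc4C[C@@]4(COC(C)(C)O4)[C@H]3C=O)cc(OC)c2OCc2ccccc2)c1OCc1ccccc1 | intermediate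
31 | 1,2-trans aldehyde | COc1cc(C2OCCO2)cc(-c2cc([C@H]3c4cc(OCc5ccccc5)c(OC)cc4C[C@@]4(COC(C)(C)O4)[C@@H]3C=O)cc(OC)c2OCc2ccccc2)c1OCc1ccccc1 | intermediate
32 | 1,2-trans primary alcohol | COc1cc(C2OCCO2)cc(-c2cc([C@H]3c4cc(OCc5ccccc5)c(OC)cc4C[C@@]4(COC(C)(C)O4)[C@@H]3CO)cc(OC)c2OCc2ccccc2)c1OCc1ccccc1 | intermediate
33 | triol aldehyde | COc1cc(C=O)cc(-c2cc([C@H]3c4cc(OCc5ccccc5)c(OC)cc4C[C@@](O)(CO)[C@@H]3CO)cc(OC)c2OCc2ccccc2)c1OCc1ccccc1 | intermediate
34 | diacetate aldehyde | COc1cc(C=O)cc(-c2cc([C@H]3c4cc(OCc5ccccc5)c(OC)cc4C[C@@](O)(COC(C)=O)[C@@H]3COC(C)=O)cc(OC)c2OCc2ccccc2)c1OCc1ccccc1 | intermediate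
35 | (S)-malic acid | OC(=O)C[C@H](O)C(=O)O | starting material
36 | [(2S,4S)-2-tert-butyl-5-oxo-1,3-dioxolan-4-yl]acetic acid | OC(=O)C[C@@H]1O[C@H](C(C)(C)C)OC1=O | intermediate
37 | 3-(benzyloxy)-4-methoxybenzyl alcohol | COc1ccc(CO)cc1OCc1ccccc1 | starting material
38 | 3-(benzyloxy)-4-methoxybenzyl bromide | COc1ccc(CBr)cc1OCc1ccccc1 | intermediate
39 | dilithio dianion of 36 | [Li]OC(=O)CC1=C(O[Li])O[C@@H](C(C)(C)C)O1 | intermediate
40 | alkylated dioxolanone acetic acid | OC(=O)C[C@]1(Cc2ccc(OC)c(OCc3ccccc3)c2)O[C@H](C(C)(C)C)OC1=O | intermediate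
41 | (S)-4-benzyloxazolidin-2-one | O=C1N[C@@H](Cc2ccccc2)CO1 | starting material
42 | mixed pivalic anhydride of 40 | CC(C)(C)C(=O)OC(=O)C[C@]1(Cc2ccc(OC)c(OCc3ccccc3)c2)O[C@H](C(C)(C)C)OC1=O | intermediate
43 | N-acyl oxazolidinone | O=C1OC[C@H](Cc2ccccc2)N1C(=O)C[C@]1(Cc2ccc(OC)c(OCc3ccccc3)c2)O[C@H](C(C)(C)C)OC1=O | intermediate
44 | (Z)-dibutylboron enolate of 43 | CCCCB(CCCC)O/C(=C\[C@]1(Cc2ccc(OC)c(OCc3ccccc3)c2)O[C@H](C(C)(C)C)OC1=O)N1[C@@H](Cc2ccccc2)COC1=O | intermediate
45 | syn aldol | COc1cc([C@@H](O)[C@@H](C(=O)N2[C@@H](Cc3ccccc3)COC2=O)[C@]2(Cc3ccc(OC)c(OCc4ccccc4)c3)O[C@H](C(C)(C)C)OC2=O)cc(-c2cc([C@H]3c4cc(OCc5ccccc5)c(OC)cc4C[C@@](O)(COC(C)=O)[C@@H]3COC(C)=O)cc(OC)c2OCc2ccccc2)c1OCc1ccccc1 | intermediate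
46 | heptaol (tetra-O-benzyl) | COc1cc([C@@H](O)[C@@H](CO)[C@](O)(CO)Cc2ccc(OC)c(OCc3ccccc3)c2)cc(-c2cc([C@H]3c4cc(OCc5ccccc5)c(OC)cc4C[C@@](O)(CO)[C@@H]3CO)cc(OC)c2OCc2ccccc2)c1OCc1ccccc1 | intermediate
47 | tetra-O-benzyl ether of the target | COc1cc([C@H]2OC[C@](O)(Cc3ccc(OC)c(OCc4ccccc4)c3)[C@@H]2CO)cc(-c2cc([C@H]3c4cc(OCc5ccccc5)c(OC)cc4C[C@@](O)(CO)[C@@H]3CO)cc(OC)c2OCc2ccccc2)c1OCc1ccccc1 | intermediate
48 | CNP0252244.1 | COc1ccc(C[C@@]2(O)CO[C@H](c3cc(OC)c(O)c(-c4cc([C@H]5c6cc(O)c(OC)cc6C[C@@](O)(CO)[C@@H]5CO)cc(OC)c4O)c3)[C@H]2CO)cc1O | target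

## Step count and weak points

Total step count: 32.
Longest linear sequence: 22 steps (steps 1, 2, 3, 6, 8–13, 17–24, 29–32).

**Step 17.** The temperature needed for ring opening may give weak discrimination between endo and exo approach and between the two faces of the allenoate. The allenoate may also react with itself before it is captured.

The fallback sets out from 19 and comes back at 33.
- 19 is heated with commercial bis[(1R,2S,5R)-menthyl] fumarate, a dienophile class long used against aryl o-quinodimethanes.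
- Brief treatment with catalytic KOt-Bu in THF converges the adducts of one C1 configuration on the all-trans dimenthyl diester F1, which is purified by crystallisation.
- Kinetic deprotonation with LiN(i-Pr)2 at the less hindered C3–H is followed by oxidation of the enolate with 2-(phenylsulfonyl)-3-phenyloxaziridine. Oxidation from the face away from ring C should give the C3-hydroxy diester F2.
- LiAlH4 gives the triol acetal F3, and 1 M HCl in THF gives 33.

**Step 29.** The neopentyl-type enolate may add slowly. The C4′–O bond may also be lost by β-elimination with fragmentation of the dioxolanone.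

The fallback sets out from 33 (with 41 and 38) and comes back at 46. It does the aldol on an unhindered enolate and builds C4′ afterwards on a ring.
- 33 is silylated (TBSOTf, 2,6-lutidine) to the tris-TBS aldehyde F4.
- 41 is acylated (n-BuLi, methyl 4-chloro-4-oxobutanoate) to the succinyl imide F5.
- An Evans syn aldol (Bu2BOTf, Et3N) of F5 with F4, followed by lactonisation, gives the trans lactone imide F6.
- LiOH/H2O2 gives the lactone acid F7.
- The dianion (NaN(SiMe3)2, 2.2 equiv) is alkylated with 38 to the α-benzyl lactone acid F8.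
- A second enolisation (KN(SiMe3)2) and oxidation with 2-(phenylsulfonyl)-3-phenyloxaziridine, anti to the C3′ carboxylate, gives the α-hydroxy lactone acid F9.
- LiAlH4 gives the silylated heptaol F10, and Bu4NF gives 46.

**Step 31.** The benzylic cation may be captured by ring D in a Friedel–Crafts closure of a six-membered ring, and control of C2′ may be incomplete.

The fallback sets out from 45 and comes back at 47. It makes the O1′–C5′ bond by acyl transfer, so C2′–O is never broken.
- LiOH/H2O2 followed by acidification removes the auxiliary, acetates and pivalaldehyde acetal, and the C2′ hydroxyl group lactonises onto C5′ to give the hydroxy lactone acid F11.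
- BH3·SMe2 reduces the free acid to the hydroxymethyl lactone F12.
- i-Bu2AlH at −78 °C gives the lactol F13.
- Et3SiH with BF3·OEt2 at −78 °C reduces the lactol carbon to CH2 and gives 47.

## Further compounds

F1 | step 17 | all-trans dimenthyl diester | COc1cc(C2OCCO2)cc(-c2cc([C@H]3c4cc(OCc5ccccc5)c(OC)cc4C[C@@H](C(=O)O[C@@H]4C[C@H](C)CC[C@H]4C(C)C)[C@@H]3C(=O)O[C@@H]3C[C@H](C)CC[C@H]3C(C)C)cc(OC)c2OCc2ccccc2)c1OCc1ccccc1
F2 | step 17 | C3-hydroxy diester | COc1cc(C2OCCO2)cc(-c2cc([C@H]3c4cc(OCc5ccccc5)c(OC)cc4C[C@@](O)(C(=O)O[C@@H]4C[C@H](C)CC[C@H]4C(C)C)[C@@H]3C(=O)O[C@@H]3C[C@H](C)CC[C@H]3C(C)C)cc(OC)c2OCc2ccccc2)c1OCc1ccccc1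
F3 | step 17 | triol acetal | COc1cc(C2OCCO2)cc(-c2cc([C@H]3c4cc(OCc5ccccc5)c(OC)cc4C[C@@](O)(CO)[C@@H]3CO)cc(OC)c2OCc2ccccc2)c1OCc1ccccc1
F4 | step 29 | tris-TBS aldehyde | COc1cc(C=O)cc(-c2cc([C@H]3c4cc(OCc5ccccc5)c(OC)cc4C[C@@](O[Si](C)(C)C(C)(C)C)(CO[Si](C)(C)C(C)(C)C)[C@@H]3CO[Si](C)(C)C(C)(C)C)cc(OC)c2OCc2ccccc2)c1OCc1ccccc1
F5 | step 29 | succinyl imide | COC(=O)CCC(=O)N1[C@@H](Cc2ccccc2)COC1=O
F6 | step 29 | trans lactone imide | COc1cc([C@H]2OC(=O)C[C@@H]2C(=O)N2[C@@H](Cc3ccccc3)COC2=O)cc(-c2cc([C@H]3c4cc(OCc5ccccc5)c(OC)cc4C[C@@](O[Si](C)(C)C(C)(C)C)(CO[Si](C)(C)C(C)(C)C)[C@@H]3CO[Si](C)(C)C(C)(C)C)cc(OC)c2OCc2ccccc2)c1OCc1ccccc1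
F7 | step 29 | lactone acid | COc1cc([C@H]2OC(=O)C[C@@H]2C(=O)O)cc(-c2cc([C@H]3c4cc(OCc5ccccc5)c(OC)cc4C[C@@](O[Si](C)(C)C(C)(C)C)(CO[Si](C)(C)C(C)(C)C)[C@@H]3CO[Si](C)(C)C(C)(C)C)cc(OC)c2OCc2ccccc2)c1OCc1ccccc1
F8 | step 29 | α-benzyl lactone acid | COc1cc([C@H]2OC(=O)[C@@H](Cc3ccc(OC)c(OCc4ccccc4)c3)[C@@H]2C(=O)O)cc(-c2cc([C@H]3c4cc(OCc5ccccc5)c(OC)cc4C[C@@](O[Si](C)(C)C(C)(C)C)(CO[Si](C)(C)C(C)(C)C)[C@@H]3CO[Si](C)(C)C(C)(C)C)cc(OC)c2OCc2ccccc2)c1OCc1ccccc1
F9 | step 29 | α-hydroxy lactone acid | COc1cc([C@H]2OC(=O)[C@](O)(Cc3ccc(OC)c(OCc4ccccc4)c3)[C@@H]2C(=O)O)cc(-c2cc([C@H]3c4cc(OCc5ccccc5)c(OC)cc4C[C@@](O[Si](C)(C)C(C)(C)C)(CO[Si](C)(C)C(C)(C)C)[C@@H]3CO[Si](C)(C)C(C)(C)C)cc(OC)c2OCc2ccccc2)c1OCc1ccccc1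
F10 | step 29 | silylated heptaol | COc1cc([C@@H](O)[C@@H](CO)[C@](O)(CO)Cc2ccc(OC)c(OCc3ccccc3)c2)cc(-c2cc([C@H]3c4cc(OCc5ccccc5)c(OC)cc4C[C@@](O[Si](C)(C)C(C)(C)C)(CO[Si](C)(C)C(C)(C)C)[C@@H]3CO[Si](C)(C)C(C)(C)C)cc(OC)c2OCc2ccccc2)c1OCc1ccccc1
F11 | step 31 | hydroxy lactone acid | COc1cc([C@H]2OC(=O)[C@](O)(Cc3ccc(OC)c(OCc4ccccc4)c3)[C@@H]2C(=O)O)cc(-c2cc([C@H]3c4cc(OCc5ccccc5)c(OC)cc4C[C@@](O)(CO)[C@@H]3CO)cc(OC)c2OCc2ccccc2)c1OCc1ccccc1
F12 | step 31 | hydroxymethyl lactone | COc1cc([C@H]2OC(=O)[C@](O)(Cc3ccc(OC)c(OCc4ccccc4)c3)[C@@H]2CO)cc(-c2cc([C@H]3c4cc(OCc5ccccc5)c(OC)cc4C[C@@](O)(CO)[C@@H]3CO)cc(OC)c2OCc2ccccc2)c1OCc1ccccc1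
F13 | step 31 | lactol (mixture at the lactol carbon) | COc1cc([C@H]2OC(O)[C@](O)(Cc3ccc(OC)c(OCc4ccccc4)c3)[C@@H]2CO)cc(-c2cc([C@H]3c4cc(OCc5ccccc5)c(OC)cc4C[C@@](O)(CO)[C@@H]3CO)cc(OC)c2OCc2ccccc2)c1OCc1ccccc1
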